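The pyran ring (O1–C2–C3–C4–C4a–C8a) is disconnected by taking C2, the gem-dimethyl carbon, out of the O1–C3 link. The precursor is the (S)-2-(2-hydroxypropan-2-yl)-2,3-dihydrobenzofuran 6, the kinetic 5-exo product of a Shi epoxidation of a prenylated phloroacetophenone. The key step exploits two features. O1 sits on C8a ortho to the C8 acetyl group, so it is a vinylogous ester oxygen that leaves under Lewis acid, and C2 is tertiary. In one operation the carbinol is acetylated, the acetate expels O1 from the stereocentre with inversion, and O1 re-closes on CMe2. This gives the chroman with the (R)-acetoxy group. Deacylation and selective 5-O-geranylation finish the synthesis.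

Key step: step 4

Remark: chroman numbering is used throughout (O1, C2 = CMe2, C3 = CHOH, C4 = CH2, C4a, C5 = O-geranyl, C6 = H, C7 = OH, C8 = acetyl, C8a). The stereocentre C3 of the target SMILES is read as (R) and the C2'=C3' geranyl double bond as E.

Step 1
Reactants: 1 2,4,6-trihydroxyacetophenone; 2 prenyl bromide
Product: 3 3-prenyl-2,4,6-trihydroxyacetophenone
Conditions: KOH (1.0 equiv), H2O, 0 °C → rt, 1 in slight excess
Reagents that add atoms: none
Why: Phenolate C-allylation of the ambident phloroglucinol anion, where water shields the oxygens by hydrogen bonding so the soft allylic bromide is taken up at ring carbon, and the excess of 1 limits a second prenylation.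

Step 2
Reactants: 3 3-prenyl-2,4,6-trihydroxyacetophenone
Product: 4 2-hydroxy-3-prenyl-4,6-bis(pivaloyloxy)acetophenone
Conditions: PivCl (2.1 equiv), Et3N (2.5 equiv), CH2Cl2, −10 → 0 °C
Reagents that add atoms: pivaloyl chloride, CC(C)(C)C(=O)Cl
Why: Schotten–Baumann-type O-acylation in which the bulky acyl chloride takes the unchelated 4-OH and the less hindered 6-OH, whereas the 2-OH, flanked by prenyl and hydrogen-bonded to the acetyl group, stays free.

Step 3
Reactants: 4 2-hydroxy-3-prenyl-4,6-bis(pivaloyloxy)acetophenone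
Product: 6 (2S)-7-acetyl-2-(2-hydroxypropan-2-yl)-2,3-dihydrobenzofuran-4,6-diyl bis(pivalate), via (R)-epoxide 5 (not isolated)
Conditions: D-fructose-derived Shi ketone (30 mol %), Oxone, K2CO3, Bu4NHSO4 (cat.), MeCN–DMM / aq. Na2B4O7–Na2EDTA (pH ≈ 10.5), 0 °C
Reagents that add atoms: Oxone (active component KHSO5), [K+].[O-]S(=O)(=O)OO
Why: Shi asymmetric epoxidation (spiro transition state of the chiral dioxirane on a trisubstituted alkene) should give the (R)-epoxide, which the only free, adjacent phenolate opens at once at the secondary carbon by 5-exo-tet SN2 with inversion, setting the (S)-centre.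

Step 4
Reactants: 6 (2S)-7-acetyl-2-(2-hydroxypropan-2-yl)-2,3-dihydrobenzofuran-4,6-diyl bis(pivalate)
Product: 9 (3R)-3-acetoxy-8-acetyl-2,2-dimethylchroman-5,7-diyl bis(pivalate), via tertiary acetate 7 (not isolated), via acetoxonium ion 8 (not isolated)
Conditions: Ac2O (1.1 equiv), TMSOTf (5 mol %), CH2Cl2, −20 °C; then TMSOTf (to 25 mol %), 0 °C → rt
Reagents that add atoms: acetic anhydride, CC(=O)OC(C)=O
Why: Proposed new method: the tertiary carbinol is first acetylated (7), then silylation or protonation of the aryl ketone oxygen makes O1, the ether oxygen of a vinylogous ester (O1–C8a=C8–C=O), a leaving group, and the acetate carbonyl displaces it from the ring CH (future C3) from the rear to give the 1,3-dioxolan-2-ylium ion 8 with a free phenol (5-exo-tet). The phenol oxygen O1 then re-closes on the gem-dimethyl carbon (future C2), the more cation-stabilising end of 8 (6-exo-tet on the acetoxonium ion, the counterpart of a 6-endo epoxide opening), so that CMe2 is inserted into the O1–CH bond and the five-membered ring becomes the pyran ring. The closest known reaction types are neighbouring acetate participation in the solvolysis of vicinal acetoxy sulfonates, nucleophilic opening of diol-derived acetoxonium ions at the more substituted carbon, the sulfonate-triggered tetrahydrofuran-to-tetrahydropyran expansion used for polyethers, and the acetic-anhydride-induced furo-to-pyrano isomerisation of hydroxyisopropyl-dihydrofuroquinoline alkaloids. The single stereocentre is controlled by the substrate: it is inverted once in the SN2 displacement of O1 and is not touched in the re-closure, so (S)-6 should give (R)-9. The step needs attack of O1 at the tertiary and not at the secondary carbon of 8, and this is secured because return to the secondary carbon only regenerates 7 with unchanged configuration whereas the secondary acetate of 9 does not ionise again, so the equilibrium drains to 9. The pivalates leave O1 as the only phenol oxygen that can close, and the acetate cap blocks the configuration-retaining ipso exchange (Smiles type) open to a free carbinol.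

Step 5
Reactants: 9 (3R)-3-acetoxy-8-acetyl-2,2-dimethylchroman-5,7-diyl bis(pivalate)
Product: 10 (3R)-8-acetyl-2,2-dimethylchroman-3,5,7-triol
Conditions: K2CO3 (3 equiv), MeOH, rt, Ar
Reagents that add atoms: none
Why: Base-mediated transesterification (Zemplén-type methanolysis) removes both aryl pivalates and the secondary acetate by acyl–oxygen cleavage, so the C3–O bond and its (R)-configuration are retained.

Step 6
Reactants: 10 (3R)-8-acetyl-2,2-dimethylchroman-3,5,7-triol; 11 geranyl bromide
Product: 12 target, (3R)-8-acetyl-5-geranyloxy-2,2-dimethylchroman-3,7-diol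
Conditions: K2CO3 (1.1 equiv), 11 (1.05 equiv), acetone, rt → 40 °C
Reagents that add atoms: none
Why: Williamson ether synthesis in which the 5-OH, para to the acetyl group, unchelated and most acidic, is alkylated by SN2 with retention of the E-geometry, while the 7-OH (hydrogen-bonded to the acetyl group) and the C3 alcohol stay free.

Compound list
1 | 2,4,6-trihydroxyacetophenone (phloroacetophenone) | CC(=O)c1c(O)cc(O)cc1O | starting material
2 | prenyl bromide (1-bromo-3-methylbut-2-ene) | CC(C)=CCBr | starting material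
3 | 1-[2,4,6-trihydroxy-3-(3-methylbut-2-en-1-yl)phenyl]ethanone | CC(=O)c1c(O)cc(O)c(CC=C(C)C)c1O | intermediate
4 | 4-acetyl-5-hydroxy-6-(3-methylbut-2-en-1-yl)-1,3-phenylene bis(2,2-dimethylpropanoate) | CC(=O)c1c(OC(=O)C(C)(C)C)cc(OC(=O)C(C)(C)C)c(CC=C(C)C)c1O | intermediate
5 | 4-acetyl-6-{[(2R)-3,3-dimethyloxiran-2-yl]methyl}-5-hydroxy-1,3-phenylene bis(2,2-dimethylpropanoate) | CC(=O)c1c(OC(=O)C(C)(C)C)cc(OC(=O)C(C)(C)C)c(C[C@H]2OC2(C)C)c1O | intermediate
6 | (2S)-7-acetyl-2-(2-hydroxypropan-2-yl)-2,3-dihydro-1-benzofuran-4,6-diyl bis(2,2-dimethylpropanoate) | CC(=O)c1c(OC(=O)C(C)(C)C)cc(OC(=O)C(C)(C)C)c2c1O[C@@H](C2)C(C)(C)O | intermediate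
7 | (2S)-2-(2-acetoxypropan-2-yl)-7-acetyl-2,3-dihydro-1-benzofuran-4,6-diyl bis(2,2-dimethylpropanoate) | CC(=O)c1c(OC(=O)C(C)(C)C)cc(OC(=O)C(C)(C)C)c2c1O[C@@H](C2)C(C)(C)OC(C)=O | intermediate
8 | (5R)-5-[3-acetyl-2-hydroxy-4,6-bis(pivaloyloxy)benzyl]-2,4,4-trimethyl-1,3-dioxolan-2-ylium triflate | CC(=O)c1c(OC(=O)C(C)(C)C)cc(OC(=O)C(C)(C)C)c(C[C@H]2OC(C)=[O+]C2(C)C)c1O.[O-]S(=O)(=O)C(F)(F)F | intermediate
9 | (3R)-3-acetoxy-8-acetyl-2,2-dimethyl-3,4-dihydro-2H-chromene-5,7-diyl bis(2,2-dimethylpropanoate) | CC(=O)c1c(OC(=O)C(C)(C)C)cc(OC(=O)C(C)(C)C)c2c1OC(C)(C)[C@H](OC(C)=O)C2 | intermediate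
10 | 1-[(3R)-3,5,7-trihydroxy-2,2-dimethyl-3,4-dihydro-2H-chromen-8-yl]ethanone | CC(=O)c1c(O)cc(O)c2c1OC(C)(C)[C@H](O)C2 | intermediate
11 | geranyl bromide, (2E)-1-bromo-3,7-dimethylocta-2,6-diene | CC(C)=CCC/C(C)=C/CBr | starting material
12 | 1-[(3R)-5-{[(2E)-3,7-dimethylocta-2,6-dien-1-yl]oxy}-3,7-dihydroxy-2,2-dimethyl-3,4-dihydro-2H-chromen-8-yl]ethanone | CC(=O)c1c(O)cc(OC/C=C(\C)CCC=C(C)C)c2c1OC(C)(C)[C@H](O)C2 | target

Total step count: 6. Longest linear sequence: 6 steps (from 1).

Steps most likely to fail

1. Step 4. Ionisation of the tertiary acetate with loss of acetic acid, followed by elimination and aromatisation to a 2-isopropylbenzofuran, may outrun cleavage of the ring C–O bond. Alternatively that bond may not cleave at all under catalytic acid. The fallback uses known chemistry, sets out from 4 and returns at 10.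
   - DDQ in refluxing dioxane dehydrogenates the benzylic position, and oxa-6π closure gives 8-acetyl-2,2-dimethyl-2H-chromene-5,7-diyl bis(pivalate) F1.
   - Jacobsen–Katsuki epoxidation with the (R,R)-Mn(salen) catalyst (NaOCl, 4-phenylpyridine N-oxide, CH2Cl2, 0 °C) should give the (3R,4R)-3,4-epoxychroman F2.
   - Hydrogenolysis of the benzylic C4–O bond (H2, Pd/C, EtOAc) gives the (3R)-chroman-3-ol bis(pivalate) F3.
   - Methanolysis under the conditions of step 5 leads back to 10.

2. Step 3. Oxidation of the phenolate ring by the dioxirane may compete with epoxidation of the alkene. Premature loss of the 4-O-pivalate at pH 10.5 would also open the way to closure through the wrong oxygen. The fallback sets out from 4 and returns at 6.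
   - The free phenol is masked (TBSCl, imidazole, DMF) as the 2-O-TBS ether F4.
   - The Shi epoxidation is run on this neutral substrate, and the (R)-epoxy silyl ether F5 is isolated.
   - TBAF (THF, 0 °C) releases the phenolate in a separate operation, which closes 5-exo with inversion to 6.

3. Step 1. Double C-prenylation, dearomatising gem-dialkylation and O-alkylation may erode the mono-C-prenyl product. The fallback sets out from 1 and returns at 4, replacing steps 1 and 2.
   - Pivaloyl chloride (2 equiv, Et3N) gives 2-hydroxy-4,6-bis(pivaloyloxy)acetophenone F6.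
   - Its remaining phenol is O-alkylated with methyl 2-methylbut-3-en-2-yl carbonate under Pd(PPh3)4 (Tsuji–Trost O-allylation at the tertiary terminus) to the 1,1-dimethylallyl aryl ether F7.
   - Aromatic Claisen rearrangement (N,N-diethylaniline, 110–140 °C) transfers the allyl unit, with transposition of its ends, to the only free ortho carbon and delivers 4.

Further compounds
F1 | step 4 | 8-acetyl-2,2-dimethyl-2H-chromene-5,7-diyl bis(2,2-dimethylpropanoate) | CC(=O)c1c(OC(=O)C(C)(C)C)cc(OC(=O)C(C)(C)C)c2c1OC(C)(C)C=C2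
F2 | step 4 | (3R,4R)-8-acetyl-3,4-epoxy-2,2-dimethylchroman-5,7-diyl bis(2,2-dimethylpropanoate) | CC(=O)c1c(OC(=O)C(C)(C)C)cc(OC(=O)C(C)(C)C)c2c1OC(C)(C)[C@@H]3O[C@H]23
F3 | step 4 | (3R)-8-acetyl-3-hydroxy-2,2-dimethylchroman-5,7-diyl bis(2,2-dimethylpropanoate) | CC(=O)c1c(OC(=O)C(C)(C)C)cc(OC(=O)C(C)(C)C)c2c1OC(C)(C)[C@H](O)C2
F4 | step 3 | 4-acetyl-5-(tert-butyldimethylsilyloxy)-6-(3-methylbut-2-en-1-yl)-1,3-phenylene bis(2,2-dimethylpropanoate) | CC(=O)c1c(OC(=O)C(C)(C)C)cc(OC(=O)C(C)(C)C)c(CC=C(C)C)c1O[Si](C)(C)C(C)(C)C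
F5 | step 3 | 4-acetyl-5-(tert-butyldimethylsilyloxy)-6-{[(2R)-3,3-dimethyloxiran-2-yl]methyl}-1,3-phenylene bis(2,2-dimethylpropanoate) | CC(=O)c1c(OC(=O)C(C)(C)C)cc(OC(=O)C(C)(C)C)c(C[C@H]2OC2(C)C)c1O[Si](C)(C)C(C)(C)C
F6 | step 1 | 4-acetyl-5-hydroxy-1,3-phenylene bis(2,2-dimethylpropanoate) | CC(=O)c1c(O)cc(OC(=O)C(C)(C)C)cc1OC(=O)C(C)(C)C
F7 | step 1 | 4-acetyl-5-[(2-methylbut-3-en-2-yl)oxy]-1,3-phenylene bis(2,2-dimethylpropanoate) | CC(=O)c1c(OC(C)(C)C=C)cc(OC(=O)C(C)(C)C)cc1OC(=O)C(C)(C)C
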